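## Retrosynthetic overview

1. The CH2 bridge is cut last. It gives the chiral ring B acid (free C6-H), a one-carbon aminal, and the ring A ketone 1-(2,6-dihydroxy-4-methoxyphenyl)hexan-1-one (Mannich, elimination, Michael cascade).
2. The prenyl group comes from an allyl group by cross metathesis.
3. Key bond: quaternary carbon to allyl CH2. The methyl-bearing carbon of aromatic 3-methyl-butanoylphloroglucinol is a natural nucleophile. It is made electrophilic as a chiral aryloxy-λ3-iodane (phenoxenium/enolonium equivalent) and attacked by allylsilane, also a natural nucleophile. This one step dearomatises ring B and sets the only stereocentre.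
4. Both aryl ketones come from Friedel–Crafts acylation of (methyl)phloroglucinol. Ring A gets its 4-OMe by selective O-methylation.
5. No ring is built. Ring A and ring B are bought as benzene rings, and ring B is dearomatised in step 2.

Assumption: β-triketone rings are drawn in the tautomer of the target SMILES. The facial sense of the new step cannot be predicted, so one calibration run settles the choice of catalyst enantiomer.

Catalyst of step 2 (commercial, derived from lactate ester and 2-iodoresorcinol): C2-symmetric 2-iodo-1,3-bis[1-(mesitylcarbamoyl)ethoxy]benzene, Ic1c(OC(C)C(=O)Nc2c(C)cc(C)cc2C)cccc1OC(C)C(=O)Nc1c(C)cc(C)cc1C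

## Route

Step 1
Reactants: 1 2-methylphloroglucinol (2-methylbenzene-1,3,5-triol); 2 butanoic acid
Product: 3 1-(2,4,6-trihydroxy-3-methylphenyl)butan-1-one
Conditions: BF3·OEt2 (as solvent), 80 °C, 2 h; then H2O
Reagents that add atoms: none
Why: Friedel–Crafts acylation of a very electron-rich arene whose two free positions are equivalent, and the first acyl group (held as its BF2 chelate) stops a second acylation.

Step 2
Reactants: 3 1-(2,4,6-trihydroxy-3-methylphenyl)butan-1-one; 4 allyltrimethylsilane
Product: 6 (R)-2-butanoyl-3,5-dihydroxy-4-methyl-4-(prop-2-en-1-yl)cyclohexa-2,5-dien-1-one, via aryloxy-λ3-iodane 5 (not isolated)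
Conditions: 2-iodo-1,3-bis[1-(mesitylcarbamoyl)ethoxy]benzene (15 mol %, whichever enantiomer leads to (R)-6), mCPBA (1.0 equiv, added over 6 h), 4 (4 equiv), CH2Cl2/(CF3)2CHOH 10:1, −20 °C
Reagents that add atoms: none
Why: Proposed new method: mCPBA oxidises the iodoarene to a chiral trivalent-iodine species that exchanges a ligand for the free, most acidic 4-OH of 3 to give 5, in which the normally nucleophilic ring carbons are electrophilic (phenoxenium/enolonium equivalent); C1 is switched off by the acyl group and the methyl-bearing C3 carries the best-stabilised positive charge, so the π-nucleophile 4 attacks C3 in an SN2′-type displacement of the iodoarene (β-silyl cation, then loss of the silyl group), which dearomatises the ring and builds the quaternary centre, while the hydrogen-bonded lactamide arms hold iodine over one ring face so that 4 enters from the open face to give (R)-6; the closest known reaction types are the racemic hypervalent-iodine oxidative Hosomi–Sakurai allylation of 4-alkylphenols and 2-alkoxynaphthols, and the enantioselective dearomatising (Kita-type) spirolactonisation and hydroxylation of phenols with this class of chiral iodoarene catalyst.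

Step 3
Reactants: 6 (R)-2-butanoyl-3,5-dihydroxy-4-methyl-4-(prop-2-en-1-yl)cyclohexa-2,5-dien-1-one
Product: 7 (R)-2-butanoyl-3,5-dihydroxy-4-methyl-4-(3-methylbut-2-en-1-yl)cyclohexa-2,5-dien-1-one
Conditions: second-generation Grubbs catalyst (H2IMes)(PCy3)Cl2Ru=CHPh (5 mol %), 2-methyl-2-butene/CH2Cl2 1:1, 40 °C, sealed tube
Reagents that add atoms: 2-methyl-2-butene, CC=C(C)C
Why: Olefin cross metathesis of a terminal allyl group on a quaternary carbon with excess 2-methyl-2-butene is the standard allyl-to-prenyl exchange, and at 40 °C the all-carbon stereocentre is untouched (no Cope or retro-Claisen shift).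

Step 4
Reactants: 8 phloroglucinol (benzene-1,3,5-triol); 9 hexanoic acid
Product: 10 1-(2,4,6-trihydroxyphenyl)hexan-1-one
Conditions: BF3·OEt2 (as solvent), 85 °C, 2 h; then H2O
Reagents that add atoms: none
Why: Friedel–Crafts acylation at one of three equivalent positions, which stops at the monoketone because the chelated acyl group deactivates the ring.

Step 5
Reactants: 10 1-(2,4,6-trihydroxyphenyl)hexan-1-one
Product: 11 1-(2,6-dihydroxy-4-methoxyphenyl)hexan-1-one
Conditions: Me2SO4 (1.0 equiv), K2CO3 (1.0 equiv), acetone, reflux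
Reagents that add atoms: dimethyl sulfate, COS(=O)(=O)OC
Why: Selective Williamson O-methylation, since the 4-OH is the most acidic and the only one not hydrogen-bonded to the ketone, and the hard electrophile avoids C-methylation.

Step 6
Reactants: 7 (R)-2-butanoyl-3,5-dihydroxy-4-methyl-4-(3-methylbut-2-en-1-yl)cyclohexa-2,5-dien-1-one; 11 1-(2,6-dihydroxy-4-methoxyphenyl)hexan-1-one
Product: 14 elaphopilosin B, via Mannich base 12 (not isolated), via methylene trione 13 (not isolated)
Conditions: 7, CH2(NMe2)2 (1.0 equiv), THF, 0 °C to rt, 1 h; then 11 (2 equiv), 40 °C; 1 M HCl work-up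
Reagents that add atoms: bis(dimethylamino)methane, CN(C)CN(C)C
Why: Mannich reaction at the only free carbon (C6) of the acidic enol 7 gives zwitterion 12, which loses Me2NH (E1cB) to the methylene trione 13, and the phenolate of 11 adds through one of its two equivalent ring carbons (Michael-type Friedel–Crafts alkylation); the excess of 11 suppresses double alkylation, and the quaternary stereocentre takes no part.

## Compound list

1 | 2-methylbenzene-1,3,5-triol (2-methylphloroglucinol) | Cc1c(O)cc(O)cc1O | starting material
2 | butanoic acid | CCCC(=O)O | starting material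
3 | 1-(2,4,6-trihydroxy-3-methylphenyl)butan-1-one | CCCC(=O)c1c(O)c(C)c(O)cc1O | intermediate
4 | allyltrimethylsilane | C=CC[Si](C)(C)C | starting material
5 | (4-butanoyl-3,5-dihydroxy-2-methylphenoxy)(3-chlorobenzoyloxy){2,6-bis[1-(mesitylcarbamoyl)ethoxy]phenyl}-λ3-iodane (hand of the catalyst not drawn here or in the overview) | CCCC(=O)c1c(O)c(C)c(OI(OC(=O)c2cccc(Cl)c2)c2c(OC(C)C(=O)Nc3c(C)cc(C)cc3C)cccc2OC(C)C(=O)Nc2c(C)cc(C)cc2C)cc1O | intermediate
6 | (R)-2-butanoyl-3,5-dihydroxy-4-methyl-4-(prop-2-en-1-yl)cyclohexa-2,5-dien-1-one | O=C1C=C(O)[C@@](C)(CC=C)C(O)=C1C(=O)CCC | intermediate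
7 | (R)-2-butanoyl-3,5-dihydroxy-4-methyl-4-(3-methylbut-2-en-1-yl)cyclohexa-2,5-dien-1-one | O=C1C=C(O)[C@@](C)(CC=C(C)C)C(O)=C1C(=O)CCC | intermediate
8 | benzene-1,3,5-triol (phloroglucinol) | Oc1cc(O)cc(O)c1 | starting material
9 | hexanoic acid | CCCCCC(=O)O | starting material
10 | 1-(2,4,6-trihydroxyphenyl)hexan-1-one | CCCCCC(=O)c1c(O)cc(O)cc1O | intermediate
11 | 1-(2,6-dihydroxy-4-methoxyphenyl)hexan-1-one | CCCCCC(=O)c1c(O)cc(OC)cc1O | intermediate
12 | (R)-2-butanoyl-6-[(dimethylamino)methyl]-3,5-dihydroxy-4-methyl-4-(3-methylbut-2-en-1-yl)cyclohexa-2,5-dien-1-one | O=C1C(CN(C)C)=C(O)[C@@](C)(CC=C(C)C)C(O)=C1C(=O)CCC | intermediate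
13 | 2-butanoyl-3-hydroxy-4-methyl-6-methylidene-4-(3-methylbut-2-en-1-yl)cyclohex-2-ene-1,5-dione (same spatial arrangement as 7; the descriptor reads S only because the CIP ranking changes) | O=C1C(=C)C(=O)[C@@](C)(CC=C(C)C)C(O)=C1C(=O)CCC | intermediate
14 | elaphopilosin B, (R)-2-butanoyl-6-[(3-hexanoyl-2,4-dihydroxy-6-methoxyphenyl)methyl]-3,5-dihydroxy-4-methyl-4-(3-methylbut-2-en-1-yl)cyclohexa-2,5-dien-1-one | CCCCCC(=O)c1c(O)cc(OC)c(CC2=C(O)[C@@](C)(CC=C(C)C)C(O)=C(C(=O)CCC)C2=O)c1O | target

## Step count and risks

Total step count: 6. Longest linear sequence: 4 (steps 1, 2, 3, 6).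

**Risk 1 (step 2).**
- The aryloxy-iodane may ionise to a free phenoxenium ion, which would give low ee.
- The electrophile may be captured by 3-chlorobenzoate or at the unsubstituted C5.
- The methyl group may lose a proton to give a quinone methide.
- The product may be oxidised a second time.

The fallback sets out from 3 and comes back at 6. It keeps the same polarity-reversed bond formation but gives up catalyst control. Compounds 3 and 4 with PhI(OAc)2 in (CF3)2CHOH at 0 °C give the racemic allyl dienone F1. F1 is a vinylogous carboxylic acid (pKa about 5), so it is resolved through its salts with 1-phenylethylamine from EtOAc/hexane, the amine enantiomer that crystallises with the (R)-acid being chosen by trial. The less soluble salt of the (R)-acid F2 is recrystallised to constant rotation. The more soluble diastereomeric salt F3 stays in the liquor. 1 M HCl then releases 6 from F2.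

**Risk 2 (step 6).**
- Retro-Michael exchange of methylene-bridged phloroglucinols can scramble the halves into symmetric dimers.
- Compound 11 can be alkylated twice.
- Compound 13 can oligomerise.

The fallback sets out from 11 and comes back at 14, with the roles of the two halves reversed. Compound 11 is aminomethylated with CH2(NMe2)2 (1.0 equiv) to the isolated benzylic amine F4. MeI converts F4 into the quaternary ammonium iodide F5. F5 is stirred with 7 and K2CO3 in MeCN at rt. F5 loses NMe3 to give the ring A ortho-quinone methide F6. The only nucleophile F6 meets is the enolate of 7, which has a single free carbon, and this addition gives 14.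

**Risk 3 (step 3).**
- The acidic, chelating β-triketone may deactivate the ruthenium carbene.
- It may also promote allyl-to-propenyl isomerisation.

The fallback sets out from 6 and comes back at 7, with both enol OH groups masked for the duration of the metathesis. N,O-bis(trimethylsilyl)acetamide in CH2Cl2 gives the bis(trimethylsilyl) ether F7. The same metathesis in the same flask gives the prenyl bis(trimethylsilyl) ether F8. Aqueous citric acid in THF at rt removes the silyl groups to give 7.

## Further compounds

F1 | step 2 | racemic 2-butanoyl-3,5-dihydroxy-4-methyl-4-(prop-2-en-1-yl)cyclohexa-2,5-dien-1-one | O=C1C=C(O)C(C)(CC=C)C(O)=C1C(=O)CCC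
F2 | step 2 | 1-phenylethylammonium salt of the (R)-acid 6 (hand of the amine not drawn in F2 or F3) | O=C1C=C([O-])[C@@](C)(CC=C)C(O)=C1C(=O)CCC.CC([NH3+])c1ccccc1
F3 | step 2 | 1-phenylethylammonium salt of the (S)-enantiomer of 6 | O=C1C=C([O-])[C@](C)(CC=C)C(O)=C1C(=O)CCC.CC([NH3+])c1ccccc1
F4 | step 6 | 1-{3-[(dimethylamino)methyl]-2,6-dihydroxy-4-methoxyphenyl}hexan-1-one | CCCCCC(=O)c1c(O)cc(OC)c(CN(C)C)c1O
F5 | step 6 | (3-hexanoyl-2,4-dihydroxy-6-methoxyphenyl)methyl(trimethyl)ammonium iodide | CCCCCC(=O)c1c(O)cc(OC)c(C[N+](C)(C)C)c1O.[I-]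
F6 | step 6 | 2-hexanoyl-3-hydroxy-5-methoxy-6-methylidenecyclohexa-2,4-dien-1-one | CCCCCC(=O)C1=C(O)C=C(OC)C(=C)C1=O
F7 | step 3 | (R)-2-butanoyl-4-methyl-4-(prop-2-en-1-yl)-3,5-bis(trimethylsilyloxy)cyclohexa-2,5-dien-1-one | O=C1C=C(O[Si](C)(C)C)[C@@](C)(CC=C)C(O[Si](C)(C)C)=C1C(=O)CCC
F8 | step 3 | (R)-2-butanoyl-4-methyl-4-(3-methylbut-2-en-1-yl)-3,5-bis(trimethylsilyloxy)cyclohexa-2,5-dien-1-one | O=C1C=C(O[Si](C)(C)C)[C@@](C)(CC=C(C)C)C(O[Si](C)(C)C)=C1C(=O)CCC
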